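**Retrosynthetic overview**
- The 3'-OH is installed last, by directed lithiation/borylation/oxidation at the only ring-B C–H flanked by two OMe groups of the (S)-isoflavan.
- The (S)-isoflavan comes from a 7-hydroxyisoflavylium (3-aryl-1-benzopyrylium) salt by a chiral Brønsted acid/Hantzsch ester cascade transfer hydrogenation; C3, the only stereocentre, is set by enantioselective protonation.
- The isoflavylium salt comes from acid condensation of a salicylaldehyde (ring A) with an aryl enol ether (ring B), forming C3–C4 and O1–C2.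
- The enol ether comes from 2,4,5-trimethoxybenzaldehyde by a methoxymethylene Wittig reaction.
- Ring order: rings A and B are bought; ring C (the pyran) is the only ring formed, in step 2, and is reduced in step 3.

Assumption: aldehydes 1 and 4 are bought as catalogue chemicals; the sense of induction of the new step 3 cannot be predicted safely, so the catalyst enantiomer that furnishes the (S)-isoflavan, as judged from the first run, is the one used.

**Step 1**
Reactants: 1 2,4,5-trimethoxybenzaldehyde; 2 (methoxymethyl)triphenylphosphonium chloride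
Product: 3 1,2,4-trimethoxy-5-(2-methoxyethenyl)benzene (E/Z mixture, used as such)
Conditions: 2 (1.3 equiv), KOtBu (1.3 equiv), THF, 0 → 23 °C
Reagents that add atoms: (methoxymethyl)triphenylphosphonium chloride (compound 2), [Cl-].COC[P+](c1ccccc1)(c1ccccc1)c1ccccc1
Why: Wittig olefination with the methoxymethylene ylide (one-carbon homologation) on an unhindered, non-enolisable aldehyde; the E/Z ratio does not matter because both isomers react identically in step 2.

**Step 2**
Reactants: 3 1,2,4-trimethoxy-5-(2-methoxyethenyl)benzene; 4 2,4-dihydroxy-3-methoxybenzaldehyde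
Product: 5 7-hydroxy-8-methoxy-3-(2,4,5-trimethoxyphenyl)chromenylium chloride
Conditions: HCl (4 M in dioxane, 3 equiv), AcOH/EtOAc, 0 → 23 °C, slow addition of 3; precipitate with Et2O, filter
Reagents that add atoms: hydrogen chloride, Cl
Why: Classical acid-mediated benzopyrylium synthesis, in which the enol ether (a masked arylacetaldehyde) attacks the protonated aldehyde of 4 through its aryl-bearing carbon (Prins/aldol type), the ortho-OH closes onto the oxocarbenium carbon, and loss of water and methanol aromatises ring C to the salt, which precipitates.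

**Step 3**
Reactants: 5 7-hydroxy-8-methoxy-3-(2,4,5-trimethoxyphenyl)chromenylium chloride
Product: 8 (S)-8-methoxy-3-(2,4,5-trimethoxyphenyl)chroman-7-ol, via anhydrobase 6 (not isolated), via 4H-chromene 7 (not isolated)
Conditions: NaHCO3 (3 equiv), 4 Å MS, CH2Cl2, 23 °C, 1 h, filter under Ar; then chiral IDPi acid (BINOL-derived imidodiphosphorimidate, 3,3'-aryl = 3,5-(CF3)2C6H3, N-Tf; 5 mol%; enantiomer chosen for the configuration of 8), Hantzsch ester (diethyl 2,6-dimethyl-1,4-dihydropyridine-3,5-dicarboxylate, 2.4 equiv), CHCl3 (0.05 M), 4 Å MS, −20 → 30 °C, 48 h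
Reagents that add atoms: none
Why: Proposed new method: NaHCO3 removes HCl to give the neutral quinoidal anhydrobase 6 so that the chiral acid is the only strong acid present; the confined acid re-protonates 6 to a pyrylium/chiral-anion pair that takes the first hydride at C4 to give enol ether 7; 7 is then protonated at C3 inside the chiral anion pocket and the resulting 2-oxocarbenium ion pair is trapped at C2 by the second hydride, so that this protonation/hydride-capture sequence sets the (S)-C3 centre and returns the acid; the closest known reaction type is the chiral Brønsted acid/Hantzsch ester cascade transfer hydrogenation of 3-substituted quinolines (1,4-reduction, enantioselective enamine protonation, 1,2-reduction), together with chiral-anion-paired hydride additions to pyrylium ions, neither of which has been shown to set C3 of a 3-aryl-1-benzopyrylium.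

**Step 4**
Reactants: 8 (S)-8-methoxy-3-(2,4,5-trimethoxyphenyl)chroman-7-ol
Product: 11 (S)-3-(3-hydroxy-2,4,5-trimethoxyphenyl)-8-methoxychroman-7-ol, via dilithio species 9 (not isolated), via lithium arylborate 10 (not isolated)
Conditions: n-BuLi (2.4 equiv), TMEDA (2.4 equiv), THF, 0 → 23 °C, 2 h; B(OMe)3 (3 equiv), −78 → 23 °C; AcOH, 30% H2O2, 0 °C
Reagents that add atoms: hydrogen peroxide, OO
Why: Directed ortho-metalation, in which (after the phenol is deprotonated) C3'-H is the only ring position flanked by two methoxy groups and is lithiated selectively, followed by borate formation and peroxide oxidation (1,2-aryl shift from boron to oxygen) to give the phenol without touching the non-acidic C3 stereocentre.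

**Compound list**
1 | 2,4,5-trimethoxybenzaldehyde | COc1cc(OC)c(C=O)cc1OC | starting material
2 | (methoxymethyl)triphenylphosphonium chloride | [Cl-].COC[P+](c1ccccc1)(c1ccccc1)c1ccccc1 | starting material
3 | 1,2,4-trimethoxy-5-(2-methoxyethenyl)benzene (E/Z mixture) | COC=Cc1cc(OC)c(OC)cc1OC | intermediate
4 | 2,4-dihydroxy-3-methoxybenzaldehyde | COc1c(O)ccc(C=O)c1O | starting material
5 | 7-hydroxy-8-methoxy-3-(2,4,5-trimethoxyphenyl)chromenylium chloride | [Cl-].COc1cc(OC)c(-c2c[o+]c3c(OC)c(O)ccc3c2)cc1OC | intermediate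
6 | 8-methoxy-3-(2,4,5-trimethoxyphenyl)-7H-chromen-7-one (quinoidal anhydrobase, not isolated) | COC1=C2OC=C(c3cc(OC)c(OC)cc3OC)C=C2C=CC1=O | intermediate
7 | 8-methoxy-3-(2,4,5-trimethoxyphenyl)-4H-chromen-7-ol (not isolated) | COc1cc(OC)c(C2=COc3c(OC)c(O)ccc3C2)cc1OC | intermediate
8 | (S)-8-methoxy-3-(2,4,5-trimethoxyphenyl)chroman-7-ol | COc1cc([C@H]2COc3c(ccc(O)c3OC)C2)c(OC)cc1OC | intermediate
9 | lithium (S)-3-(3-lithio-2,4,5-trimethoxyphenyl)-8-methoxychroman-7-olate (not isolated) | COc1cc([C@H]2COc3c(ccc(O[Li])c3OC)C2)c(OC)c([Li])c1OC | intermediate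
10 | dilithium trimethoxy[2,5,6-trimethoxy-3-((S)-8-methoxy-7-oxidochroman-3-yl)phenyl]borate (not isolated) | COc1cc([C@H]2COc3c(ccc([O-])c3OC)C2)c(OC)c([B-](OC)(OC)OC)c1OC.[Li+].[Li+] | intermediate
11 | (S)-3-(3-hydroxy-2,4,5-trimethoxyphenyl)-8-methoxychroman-7-ol [(3S)-7,3'-dihydroxy-8,2',4',5'-tetramethoxyisoflavan] | COc1cc([C@H]2COc3c(ccc(O)c3OC)C2)c(OC)c(O)c1OC | target

**Totals**
Total step count: 4. Longest linear sequence: 4 steps (1 → 3 → 5 → 8 → 11).

**Three steps most likely to fail**

Step 3 (the proposed new cascade). There are three main risks. The chiral ion pair has no hydrogen-bond handle near C3, so the ee may be modest. The first hydride may add at C2 instead of C4 and lead on through the 2H-chromene (the same compound as F1 below), possibly with a different selectivity. The electrophilic pyrylium may also be intercepted by the electron-rich product. The fallback uses known chemistry and sets out from 5. NaBH4 in MeOH/THF at 0 °C reduces the salt to 8-methoxy-3-(2,4,5-trimethoxyphenyl)-2H-chromen-7-ol F1. TBSCl/imidazole in DMF gives tert-butyl{[8-methoxy-3-(2,4,5-trimethoxyphenyl)-2H-chromen-7-yl]oxy}dimethylsilane F2. Iridium-catalysed asymmetric hydrogenation of the 3-aryl-2H-chromene, an established reaction class for isoflav-3-enes, then gives (S)-tert-butyl{[8-methoxy-3-(2,4,5-trimethoxyphenyl)chroman-7-yl]oxy}dimethylsilane F3; the conditions are [Ir(cod)((R)-tBu-PHOX)][B(3,5-(CF3)2C6H3)4] (2 mol%), H2 (50 bar), CH2Cl2, with the ligand configuration chosen for the (S)-product. Bu4NF in THF removes the silyl group and the sequence comes back to the route at 8.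

Step 4 (late dianion lithiation/hydroxylation). The lithium phenoxide may aggregate and slow the metalation, and the very electron-rich product may over-oxidise. The fallback moves the oxygen to the start and sets out from 1. In situ protection as the α-amino alkoxide with lithium N-methylpiperazide (LiN(CH2CH2)2NMe), then n-BuLi, B(OMe)3 and mild oxidation with N-methylmorpholine N-oxide gives 3-hydroxy-2,4,5-trimethoxybenzaldehyde F4. The Wittig reaction of step 1 with 2 (2.5 equiv of ylide) gives 2,3,6-trimethoxy-5-(2-methoxyethenyl)phenol F5. Condensation with 4 as in step 2 gives 7-hydroxy-3-(3-hydroxy-2,4,5-trimethoxyphenyl)-8-methoxychromenylium chloride F6. The step 3 cascade then passes through the anhydrobase 3-(3-hydroxy-2,4,5-trimethoxyphenyl)-8-methoxy-7H-chromen-7-one F7 and the enol ether 3-(3-hydroxy-2,4,5-trimethoxyphenyl)-8-methoxy-4H-chromen-7-ol F8, and comes back to the route at 11.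

Step 2 (one-pot pyrylium formation). The enol ether may oligomerise in strong acid, or the salt may fail to crystallise. The fallback builds ring C at the coumarin oxidation level and sets out from 4. Perkin–Oglialoro condensation with bought (2,4,5-trimethoxyphenyl)acetic acid F9 (Ac2O, Et3N, 110 °C) gives 8-methoxy-2-oxo-3-(2,4,5-trimethoxyphenyl)-2H-chromen-7-yl acetate F10. i-Bu2AlH (3.5 equiv, CH2Cl2, −78 °C) cleaves the acetate and reduces the lactone to the racemic lactol 8-methoxy-3-(2,4,5-trimethoxyphenyl)-2H-chromene-2,7-diol F11. HCl in AcOH/Et2O ionises the lactol with loss of water, and the sequence comes back to the route at 5.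

**Further compounds**
F1 | step 3 | 8-methoxy-3-(2,4,5-trimethoxyphenyl)-2H-chromen-7-ol | COc1cc(OC)c(C2=Cc3ccc(O)c(OC)c3OC2)cc1OC
F2 | step 3 | tert-butyl{[8-methoxy-3-(2,4,5-trimethoxyphenyl)-2H-chromen-7-yl]oxy}dimethylsilane | COc1cc(OC)c(C2=Cc3ccc(O[Si](C)(C)C(C)(C)C)c(OC)c3OC2)cc1OC
F3 | step 3 | (S)-tert-butyl{[8-methoxy-3-(2,4,5-trimethoxyphenyl)chroman-7-yl]oxy}dimethylsilane | COc1cc([C@H]2COc3c(ccc(O[Si](C)(C)C(C)(C)C)c3OC)C2)c(OC)cc1OC
F4 | step 4 | 3-hydroxy-2,4,5-trimethoxybenzaldehyde | COc1cc(C=O)c(OC)c(O)c1OC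
F5 | step 4 | 2,3,6-trimethoxy-5-(2-methoxyethenyl)phenol (E/Z mixture) | COC=Cc1cc(OC)c(OC)c(O)c1OC
F6 | step 4 | 7-hydroxy-3-(3-hydroxy-2,4,5-trimethoxyphenyl)-8-methoxychromenylium chloride | [Cl-].COc1cc(-c2c[o+]c3c(OC)c(O)ccc3c2)c(OC)c(O)c1OC
F7 | step 4 | 3-(3-hydroxy-2,4,5-trimethoxyphenyl)-8-methoxy-7H-chromen-7-one | COC1=C2OC=C(c3cc(OC)c(OC)c(O)c3OC)C=C2C=CC1=O
F8 | step 4 | 3-(3-hydroxy-2,4,5-trimethoxyphenyl)-8-methoxy-4H-chromen-7-ol | COc1cc(C2=COc3c(OC)c(O)ccc3C2)c(OC)c(O)c1OC
F9 | step 2 | (2,4,5-trimethoxyphenyl)acetic acid | COc1cc(OC)c(CC(=O)O)cc1OC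
F10 | step 2 | 8-methoxy-2-oxo-3-(2,4,5-trimethoxyphenyl)-2H-chromen-7-yl acetate | CC(=O)Oc1ccc2cc(-c3cc(OC)c(OC)cc3OC)c(=O)oc2c1OC
F11 | step 2 | 8-methoxy-3-(2,4,5-trimethoxyphenyl)-2H-chromene-2,7-diol (racemic) | COc1cc(OC)c(C2=Cc3ccc(O)c(OC)c3OC2O)cc1OC
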